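The readings were computed with made-up constants, and the scatter is random.

Product in cedar and larch appears as electrophile goes: at 2.00 min cedar reads 72% product with 29% electrophile left, larch 55% with 43%. Cedar, with the smaller charge, has lost the larger share.

| setting | cedar | larch | flask |
|---|---|---|---|
| electrophile | 0.13 M | 0.30 M | 0.20 M |
| free base | 0.60 M | 0.60 M | 0.600 M |
| gas | 12 mM (held) | 12 mM (held) | 12 mM (held) |
| remark | run made earlier | run made earlier |  |
| time |  |  | 4.0 min |

| run | time / min | electrophile / % | product / % |
|---|---|---|---|
| cedar | 0.333 | 86 | 12 |
| cedar | 0.667 | 69 | 26 |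
| cedar | 1.00 | 56 | 42 |
| cedar | 1.33 | 51 | 52 |
| cedar | 1.50 | 45 | 56 |
| cedar | 2.00 | 29 | 72 |
| cedar | 2.50 | 24 | 83 |
| larch | 0.167 | 92 | 7 |
| larch | 0.333 | 91 | 10 |
| larch | 0.667 | 82 | 15 |
| larch | 1.00 | 72 | 27 |
| larch | 1.33 | 62 | 36 |
| larch | 2.00 | 43 | 55 |
| larch | 2.50 | 39 | 64 |

(standard deviation of a reading: 2 percentage points)

- at the start none of the gas is in solution

1. amount of electrophile in percent of the electrophile charged, at 50 s, 2.0 min and 4.0 min

My own reckoning starts from a supposition. Suppose the electrophile's partner comes from the gas and is held steady between feed and use. Loss then climbs with electrophile towards a ceiling.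

Two numbers describe that curve. Cedar and larch at their common time give the knee, the electrophile level at which loss runs at half its ceiling, as 99.9% of the flask's charge. The ceiling reads 0.849 min⁻¹ in flask charges. Both are readings and carry the scatter.

The time to any remainder is the knee times the logarithm of charge over remainder, plus the amount lost, all divided by the ceiling. For a given fraction lost, the knee term is the same for every charge, while the amount lost grows with the charge. On this curve cedar, at 65.0% of the flask's charge, loses half its charge by 1.20 min, and the flask needs 1.40 min.

The forecast gives 70%, 36% and 9%, on the ground “so the rate saturates in electrophile”. My curve runs slightly ahead of it, reaching those remainders at 0.773 min, 1.96 min and 3.91 min.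

The flask gives 71.5%, 37.8% and 8.51%, and the forecast stands within its margin.

    electrophile + nucleophile → acid set free + product (k = 1.30 M⁻¹ s⁻¹)
    nucleophile + acid set free ⇌ protonated nucleophile, settled at all times (K = 1100 M⁻¹)
    acid set free + free base ⇌ salt of the base (K = 30000 M⁻¹, k = 2.50 M⁻¹ s⁻¹)
    gas ⇌ nucleophile, rate k4*(csat - [nucleophile]) (kL = 0.200 s⁻¹)
    acid set free → by-product carried off (k = 0.0160 s⁻¹)

A run reading outside that margin at 4.0 min would overturn it. Free nucleophile in the flask rises from 0.00542 M at 0.400 min to 0.0109 M at 4.00 min, still below the saturation level of 12 mM. With the knee, the flask's remainder falls at 3.98 min. In cedar, the same knee places 56% at 1.02 min, and cedar read it at 1.00 min.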